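Wednesday's flask shows, at 20.0 h, 23% target, 10% starting material and 16% isomer of the product, together 49.0% of the solid substrate charged, against 56.0% at 12.0 h.

| setting | Wednesday's | flask |
|---|---|---|
| solid substrate | 0.29 M | 0.29 M |
| remark | the very flask that is asked about, followed so far |  |
| time |  | 10 d |

Wednesday's run (percent of the solid substrate charged)

| time / h | target / % | starting material / % | isomer of the product / % |
|---|---|---|---|
| 1.50 | 5 | 17 | 4 |
| 2.50 | 5 | 23 | 8 |
| 4.00 | 10 | 26 | 11 |
| 8.00 | 24 | 29 | 20 |
| 12.0 | 23 | 14 | 19 |
| 20.0 | 23 | 10 | 16 |

(readings scatter by 1.5 percentage points)

* at 10 d, what has stopped the reaction, if anything has (for what has run out or reacted, a solid counts together with what of it has only dissolved) (all of the solid substrate has reacted / forward and back rates have come level / it is still moving)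
* target at 10 d, in percent of the solid substrate charged
* starting material at 10 d, in percent of the solid substrate charged
* isomer of the product at 10 d, in percent of the solid substrate charged

- as a solid, counted per litre of solution: solid substrate
- the numbers in the tables scatter by 1.5 percentage points (one standard deviation)
- on the list of suspects stand: starting material <-> dormant form; isomer of the product <-> starting material; starting material <-> target; solid substrate <-> starting material; target <-> isomer of the product
- at the start none of the solid substrate is in solution
- what has only dissolved of solid substrate counts as not reacted
- the reaction counts as stopped when no species that holds the solid substrate changes by six tenths of a point or more over the second half of the time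
- starting material means what is dissolved; the solid is not counted in it

This visible share of the flask falls by 7 percentage points in 8.00 h. I replace the curve by its mean slope and ask how long the share left at 20.0 h would last on that slope. That gives 2.33 d, my emptying time, a turnover time of the visible pool. The loss carries a scatter of 3.7 points, so the slow end of this time is 4.91 d. A real curve may also bend, so I take the figure as a scale, not a date.

The first setting is the time. The 10 d of this flask exceed the emptying time and its slow end, so I expect the drain to have ended and target and isomer of the product to stand well under their last readings. The second setting is the charge. Each suspect past the solid has one species on each side, so by hand the percentages stay put when the charge changes, provided the solid dissolves.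

The forecast differs from me: 24% target, 9% starting material, 14% isomer of the product, close to the last reading taken over, and its ending is: forward and back rates have come level. Its ground: “The flat target suggests reversible steps approaching equilibrium”.

The flask gives 10.7% target, 7.65% starting material and 7.39% isomer of the product, and its ending is: forward and back rates have come level.

    starting material ⇌ dormant form (K = 9.70, k = 0.180 h⁻¹)
    isomer of the product ⇌ starting material (k = 0.270 h⁻¹)
    starting material ⇌ target (K = 1.40, k = 0.100 h⁻¹)
    solid substrate ⇌ starting material, rate k4*(cs4 - [starting material]) while solid is left; crystals form when [starting material] > cs4 (solubility = 0.200 M, k = 0.300 h⁻¹)
    target ⇌ isomer of the product (K = 0.690, k = 0.130 h⁻¹)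

The visible share of this flask does not empty: it stops at 25.7%, with 74.2% in the dormant form, a thermodynamic end rather than a kinetic one. The emptying time counts from the reading at 20.0 h, so on the clock it ends at 3.17 d. The neighbouring flask, the same charge left until 2.5 d, is read before that, and the mean slope gives it a visible share of 13.9%. That neighbouring flask reads 8.09% starting material, 8.04% isomer of the product and 11.8% target, together 27.9%.

The runs come from a simulation on assumed constants; scatter was added.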